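**Nothing to read.** You cannot read this share off the runs, since no run shows the over-reaction product. So a quick number has to be reckoned.

| flask | electrophile | free base | protonated nucleophile | remark | time |
|---|---|---|---|---|---|
| red | 0.40 M | 0.96 M (in portions, 3) | 0.96 M | run made earlier; portions every 12 min |  |
| ochre | 1.6 M | 0.96 M (in portions, 3) | 0.96 M | run made earlier; portions every 12 min |  |
| teal | 0.80 M | 1.4 M (in portions, 3) | 0.96 M | run made earlier; portions every 12 min |  |
| Monday's | 0.80 M | 0.960 M | 0.960 M | everything together at the start | 12 min |
| Thursday's | 0.80 M | 0.960 M (in portions, 3) | 0.960 M | the portions of free base follow each other after 12 min, the first at the start | 40 min |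

| run | time / min | target / % | side product / % |
|---|---|---|---|
| red | 12.0 | 17.7 | 0.6 |
| red | 25.0 | 29.0 | 2.8 |
| red | 40.0 | 31.4 | 3.6 |
| red | 50.0 | 28.3 | 6.5 |
| ochre | 4.00 | 6.3 | 1.9 |
| ochre | 8.00 | 7.3 | 3.4 |
| ochre | 20.0 | 14.7 | 7.1 |
| ochre | 50.0 | 18.8 | 16.3 |
| teal | 4.00 | 7.4 | 0 |
| teal | 8.00 | 12.9 | 0 |
| teal | 20.0 | 25.1 | 3.4 |
| teal | 50.0 | 22.2 | 7.9 |

(scatter of a reading: 1 percentage point)

* which of the two ends with the higher share of target in all that became target or side product or over-reaction product ("neither" if they lie within 2 percentage points) (Monday's / Thursday's / neither)
* share of target in all that became target or side product or over-reaction product, Monday's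
* share of target in all that became target or side product or over-reaction product, Thursday's



**Freeze the wear.** In the red run, target falls from 31.4% at 40.0 min to 28.3% at 50.0 min. At a peak, making equals loss. I freeze the making at red's earlier rise and divide by the peak reading. That gives a wear rate of 0.0277 min⁻¹, the fraction of target lost per minute. It is a pseudo-first-order constant, with free base assumed to be the consumer and frozen.

**The reckoning.** Target builds roughly steadily from zero, so over-reaction product per target is the wear rate times the time, divided by 2. Monday's gets 0.166. Thursday's has had, averaged over its time, 70.0% of its free base added. This counts what went in, not what stands free. I simply scale the wear rate by that share, which gives 0.388. Side product per target I take from readings: red's 0.0339 at 12.0 min for Monday's, and teal's 0.356 at 50.0 min for Thursday's. The share is one over one plus both ratios. I commit to 83.3% for Monday's, higher than 57.4% for Thursday's.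

**Your hunch.** The forecast says Monday's, with 68% and 50%, and warns that “the over-reaction product was never measured”.

**The flasks.** Monday's ends at 78.1% and Thursday's at 57.4%, so the answer is Monday's.

    electrophile + nucleophile → acid set free + target (k = 0.120 L mol⁻¹ min⁻¹)
    nucleophile + acid set free ⇌ protonated nucleophile, settled at all times (K = 1200 L mol⁻¹)
    acid set free + free base ⇌ salt of the base, settled at all times (K = 340 L mol⁻¹)
    electrophile + acid set free → side product (k = 0.460 L mol⁻¹ min⁻¹)
    free base + target → over-reaction product (k = 0.0610 L mol⁻¹ min⁻¹)

**Time wears.** Monday's share stands high through two things acting together: the short time, and the pairing of acid set free with free base to salt of the base. Left ten times as long, Monday's falls from 78.1% to 27.7%; without the pairing it stands at 20.8%. At 12.0 min, Monday's holds 0.222 over-reaction product per target, more than my 0.166. Left until 20 min, that flask holds 0.351, against 0.277 from the wear rate. Its share stands at 68.9%.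

All runs were computed on assumed constants; noise was put on by code.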